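The constants used here are those of an exercise, and the outcome is calculated.

- If crystals outlast the run in this flask, the dissolved complex with one exchanged stays at its solubility, 0.40 mM, and I can reckon the other forms from that level.

starting complex 20 mM; gas 6.8 mM (held); time 12 h

    gas ⇌ incoming ligand, rate k1*(csat - [incoming ligand]) (k1 = 0.85 /min, csat = 6.8 mM)
    complex with one exchanged + incoming ligand ⇌ leaving ligand + complex with two exchanged (K2 = 1.8, k2 = 16 /M/min)
    complex with two exchanged + incoming ligand ⇌ leaving ligand + complex with three exchanged (K3 = 6.9, k3 = 3.6 /M/min)
    crystals ⇌ complex with one exchanged, rate k4*(cs4 - [complex with one exchanged]) while solid is left; crystals form when [complex with one exchanged] > cs4 (cs4 = 0.40 mM, k4 = 35 /min)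
    starting complex + incoming ligand ⇌ leaving ligand + complex with one exchanged (K5 = 1.3, k5 = 27 /M/min)

- what is said of complex with one exchanged includes crystals
- crystals is a solid; its amount is given per volume of the solution
- at the start none of incoming ligand is dissolved
- the reaction counts as stopped when no species that holds the starting complex changes by six tenths of a point or more over the second half of the time
- run time (flask): 12 h

* why nothing more happens at 12 h, or that something still does (it is still moving / all of the starting complex has reacted / forward and back rates have come level)
* part of the starting complex gone at 12 h
* the complex with one exchanged standing at 12 h, as a percentage of the starting complex charged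
* the complex with three exchanged standing at 12 h, as a percentage of the starting complex charged

- I take the incoming ligand at the level of the gas, 6.8 mM, and one leaving ligand per complex charged, so ρ, incoming over leaving ligand, is 0.340.
- In logarithms each exchange adds the logarithm of its equilibrium constant times ρ. Summing the forms back to ordinary numbers, the solution holds C = 2.12 mM at saturation.
- My number is the loading S, the charge over C: 9.42. Its common logarithm is 0.974, nearly one power of ten above unity.
- S above unity in this flask means crystals stay at equilibrium, and their share of the charge is one minus the reciprocal of S: 89.4%.
- Adding the dissolved part gives 91.4% for the complex with one exchanged. I also get 95.5% conversion and 2.87% for the complex with three exchanged.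
- Is one number enough? The leaving ligand tallies to 102% of the charge, so my ρ is slightly high.
- S also holds no time. With the complex with two exchanged held, the last exchange has a relaxation time τ, its equilibrium constant over its rate constant times the leaving ligand: 95.8 min. The run lasts 7.51 such times, so I expect forward and back rates to have come level.
- The forecast gives forward and back rates have come level, 95.4%, 91.4% and 2.8%, the last below mine, holding that “the mixture has stopped changing”.
- This flask gives forward and back rates have come level, 95.4%, 91.4% and 2.75%. Its crystals stand at 89.4% at 12.0 h, against my 89.4%. For the neighbour flask charged with 80 mM, the same reckoning gives ρ = 0.0850 and S = 19.4, and so crystals of 94.8%. That neighbour flask holds 95.0% as crystals at 12.0 h.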